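**Retrosynthetic overview**
- Target ⇐ Heck coupling of acrolein onto a 5-iodo-2,3-dihydrobenzofuran, after Mitsunobu isovalerate formation at its primary alcohol.
- trans-2-Aryl-3-(hydroxymethyl)dihydrobenzofuran ⇐ oxidative ring contraction (1,2-aryl shift, λ3-iodane) of a (2R)-2-aryl-2H-chromene, then acetal hydrolysis and reduction; C3 is set trans to C2 here.
- (2R)-Chromene ⇐ enantioselective annulation of 4-iodoguaiacol with O-pivaloylconiferaldehyde (C–C bond ortho to the phenol, then the C2–O bond); C2 is set here.
- Both partners ⇐ 4-iodoguaiacol (catechol, MeI, NIS) and acrolein; the C2–C3–CH2O unit and the propenal arm both come from acrolein.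
- Ring order: both benzene rings are bought as catechol; the pyran ring is formed in step 5 and contracted to the furan ring in step 6.

Assumption: the (R)-configured phosphoramide catalyst is taken to deliver the 2R chromene; if the sense of induction is the opposite, its (S)-enantiomer is used.

**Step 1**
Reactants: 1 catechol (benzene-1,2-diol)
Product: 2 guaiacol (2-methoxyphenol)
Conditions: MeI (1.0 equiv), Li2CO3 (1.1 equiv), DMF, 50 °C
Reagents that add atoms: iodomethane, IC
Why: Williamson mono-O-methylation of the symmetrical diol; with one equivalent of MeI and the weak base Li2CO3 the mono-phenoxide reacts once and the less acidic guaiacol is alkylated further only slowly, the veratrole and unreacted catechol being removed by base extraction.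

**Step 2**
Reactants: 2 guaiacol
Product: 3 para-iodoguaiacol (4-iodo-2-methoxyphenol)
Conditions: NIS (1.0 equiv), TsOH·H2O (10 mol %), MeCN, 0 °C → rt
Reagents that add atoms: N-iodosuccinimide, O=C1CCC(=O)N1I
Why: Electrophilic aromatic iodination, directed para to the free hydroxyl as the strongest activating group.

**Step 3**
Reactants: 3 para-iodoguaiacol
Product: 4 aryl pivalate (4-iodo-2-methoxyphenyl 2,2-dimethylpropanoate)
Conditions: PivCl (1.1 equiv), Et3N (1.3 equiv), DMAP (5 mol %), CH2Cl2, 0 °C → rt
Reagents that add atoms: pivaloyl chloride, CC(C)(C)C(Cl)=O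
Why: Acylation (esterification) of the phenol; the hindered, electron-withdrawing pivalate makes ring B a poor migrating group and a poor cation donor in steps 5–7 and is removed by the hydride in step 7.

**Step 4**
Reactants: 4 aryl pivalate; 5 acrolein (prop-2-enal)
Product: 6 O-pivaloylconiferaldehyde ((E)-2-methoxy-4-(3-oxoprop-1-en-1-yl)phenyl 2,2-dimethylpropanoate)
Conditions: Pd(OAc)2 (3 mol %), n-Bu4NCl (1.0 equiv), NaHCO3 (2.5 equiv), acrolein (3 equiv), DMF, 50 °C
Reagents that add atoms: none
Why: Mizoroki–Heck reaction under Jeffery's ligand-free phase-transfer conditions, which couple aryl iodides with acrolein below 60 °C; syn β-hydride elimination gives the E enal and the mild base leaves the pivalate intact.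

**Step 5**
Reactants: 3 para-iodoguaiacol; 6 O-pivaloylconiferaldehyde
Product: 9 chromene (4-[(2R)-6-iodo-8-methoxy-2H-chromen-2-yl]-2-methoxyphenyl 2,2-dimethylpropanoate), via magnesium phenoxide 7 (not isolated), via racemic allylic diol 8 (not isolated)
Conditions: EtMgBr (1.0 equiv), Et2O, 0 °C, then toluene; 6 (1.0 equiv), toluene–CH2Cl2, 0 °C → rt; pH 7 buffer work-up; crude 8, (R)-3,3'-bis(2,4,6-triisopropylphenyl)-1,1'-binaphthyl-2,2'-diyl N-triflylphosphoramide (5 mol %), 4 Å molecular sieves, toluene, −60 → −30 °C
Reagents that add atoms: none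
Why: Proposed new method: a one-pot asymmetric union of a phenol and an enal to a 2-aryl-2H-chromene, in which magnesium phenoxide 7 adds through its only free ortho carbon to the magnesium-bound aldehyde in a six-membered chelate (the known ortho-specific, 1,2-selective hydroxyalkylation of aryloxymagnesium halides) to give racemic 8, whose carbinol stereocentre is erased when the strongly acidic chiral phosphoramide ionises it at low temperature to a 1,3-diarylallyl cation (a protonated vinyl ortho-quinone methide) held in a contact ion pair by the phosphoramide anion, which also hydrogen-bonds the phenol, so that the phenolic oxygen closes onto one face of the distal terminus bearing ring B and sets C2 as R; the closest known reaction types are the thermal racemic boronic-acid-mediated phenol–enal chromene annulation and chiral phosphoramide-catalysed intramolecular allylic substitutions of phenol-tethered allylic alcohols through chiral contact ion pairs.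

**Step 6**
Reactants: 9 chromene
Product: 10 acetal (4-[(2R,3R)-3-(dimethoxymethyl)-5-iodo-7-methoxy-2,3-dihydro-1-benzofuran-2-yl]-2-methoxyphenyl 2,2-dimethylpropanoate)
Conditions: PhI(OH)OTs (1.2 equiv), MeOH, −20 → 0 °C; NaHCO3 quench
Reagents that add atoms: methanol, CO
Why: Oxidative ring contraction by a 1,2-aryl shift mediated by a λ3-iodane, the reaction type established for 1,2-dihydronaphthalenes and for the 4-methoxy-2H-chromenes that react in flavanone ring contractions: the iodane adds to C3 anti to the 2-aryl group with methanol at C4, the ring A carbon then migrates from C4 to C3 with inversion as iodobenzene leaves, which places the new C3 substituent trans to the C2 aryl group, and methanol caps the resulting oxocarbenium ion as the acetal while C2 is untouched.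

**Step 7**
Reactants: 10 acetal
Product: 12 phenol alcohol (4-[(2R,3S)-3-(hydroxymethyl)-5-iodo-7-methoxy-2,3-dihydro-1-benzofuran-2-yl]-2-methoxyphenol), via aldehyde 11 (not isolated)
Conditions: 1 M aq. HCl, THF, rt; extractive work-up; then i-Bu2AlH (DIBAL-H, 5 equiv), CH2Cl2, −78 → 0 °C; aq. potassium sodium tartrate
Reagents that add atoms: water, O
Why: Acid hydrolysis of the acetal followed by hydride reduction, in which i-Bu2AlH reduces the aldehyde to the primary alcohol and cleaves the aryl pivalate in the same operation; any cis aldehyde epimerises through its enol to the favoured trans isomer before reduction, and the aryl iodide and C2 are unaffected.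

**Step 8**
Reactants: 12 phenol alcohol; 13 isovaleric acid (3-methylbutanoic acid)
Product: 14 isovalerate ([(2R,3S)-2-(4-hydroxy-3-methoxyphenyl)-5-iodo-7-methoxy-2,3-dihydro-1-benzofuran-3-yl]methyl 3-methylbutanoate)
Conditions: PPh3 (1.3 equiv), DIAD (1.3 equiv), 13 (1.5 equiv), THF, 0 °C → rt
Reagents that add atoms: none
Why: Mitsunobu esterification, chemoselective for the aliphatic hydroxyl because only it is activated as the alkoxyphosphonium ion and the carboxylic acid (pKa about 5) is the pronucleophile in preference to the phenol (pKa about 10); the reacting carbon is a CH2, so no stereocentre is touched.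

**Step 9**
Reactants: 14 isovalerate; 5 acrolein
Product: 15 CNP0272976.1 ([(2R,3S)-2-(4-hydroxy-3-methoxyphenyl)-7-methoxy-5-[(E)-3-oxoprop-1-en-1-yl]-2,3-dihydro-1-benzofuran-3-yl]methyl 3-methylbutanoate)
Conditions: Pd(OAc)2 (5 mol %), n-Bu4NCl (1.0 equiv), NaHCO3 (2.5 equiv), acrolein (4 equiv), DMF, 45 °C
Reagents that add atoms: none
Why: Mizoroki–Heck reaction under Jeffery's conditions; the weak base at 45 °C leaves the isovalerate and the para-hydroxybenzyl aryl ether at C2 intact, and syn β-hydride elimination gives the E enal.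

**Compound list**
1 | catechol (benzene-1,2-diol) | Oc1ccccc1O | starting material
2 | guaiacol (2-methoxyphenol) | COc1ccccc1O | intermediate
3 | para-iodoguaiacol (4-iodo-2-methoxyphenol) | COc1cc(I)ccc1O | intermediate
4 | 4-iodo-2-methoxyphenyl 2,2-dimethylpropanoate | COc1cc(I)ccc1OC(=O)C(C)(C)C | intermediate
5 | acrolein (prop-2-enal) | C=CC=O | starting material
6 | (E)-2-methoxy-4-(3-oxoprop-1-en-1-yl)phenyl 2,2-dimethylpropanoate | COc1cc(/C=C/C=O)ccc1OC(=O)C(C)(C)C | intermediate
7 | bromomagnesium 4-iodo-2-methoxyphenoxide | COc1cc(I)ccc1O[Mg]Br | intermediate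
8 | racemic 4-[(E)-3-hydroxy-3-(2-hydroxy-5-iodo-3-methoxyphenyl)prop-1-en-1-yl]-2-methoxyphenyl 2,2-dimethylpropanoate | COc1cc(I)cc(C(O)/C=C/c2ccc(OC(=O)C(C)(C)C)c(OC)c2)c1O | intermediate
9 | 4-[(2R)-6-iodo-8-methoxy-2H-chromen-2-yl]-2-methoxyphenyl 2,2-dimethylpropanoate | COc1cc(I)cc2C=C[C@@H](Oc12)c3ccc(OC(=O)C(C)(C)C)c(OC)c3 | intermediate
10 | 4-[(2R,3R)-3-(dimethoxymethyl)-5-iodo-7-methoxy-2,3-dihydro-1-benzofuran-2-yl]-2-methoxyphenyl 2,2-dimethylpropanoate | COc1cc([C@@H]2Oc3c(OC)cc(I)cc3[C@H]2C(OC)OC)ccc1OC(=O)C(C)(C)C | intermediate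
11 | 4-[(2R,3R)-3-formyl-5-iodo-7-methoxy-2,3-dihydro-1-benzofuran-2-yl]-2-methoxyphenyl 2,2-dimethylpropanoate | COc1cc([C@@H]2Oc3c(OC)cc(I)cc3[C@H]2C=O)ccc1OC(=O)C(C)(C)C | intermediate
12 | 4-[(2R,3S)-3-(hydroxymethyl)-5-iodo-7-methoxy-2,3-dihydro-1-benzofuran-2-yl]-2-methoxyphenol | COc1cc([C@@H]2Oc3c(OC)cc(I)cc3[C@H]2CO)ccc1O | intermediate
13 | isovaleric acid (3-methylbutanoic acid) | CC(C)CC(O)=O | starting material
14 | [(2R,3S)-2-(4-hydroxy-3-methoxyphenyl)-5-iodo-7-methoxy-2,3-dihydro-1-benzofuran-3-yl]methyl 3-methylbutanoate | COc1cc([C@@H]2Oc3c(OC)cc(I)cc3[C@H]2COC(=O)CC(C)C)ccc1O | intermediate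
15 | CNP0272976.1, [(2R,3S)-2-(4-hydroxy-3-methoxyphenyl)-7-methoxy-5-[(E)-3-oxoprop-1-en-1-yl]-2,3-dihydro-1-benzofuran-3-yl]methyl 3-methylbutanoate | COc1cc([C@@H]2Oc3c(OC)cc(/C=C/C=O)cc3[C@H]2COC(=O)CC(C)C)ccc1O | target

**Step count and risks**

Total steps: 9. Longest linear sequence: 9 steps (1 → 2 → 3 → 4 → 6 → 9 → 10 → 12 → 14 → 15; compound 3 enters twice, in steps 3 and 5).

The three steps most likely to fail:

1) Step 5, the proposed new annulation. The risks are a sluggish ortho-hydroxyalkylation of the iodine-deactivated phenoxide, premature racemic ring closure of 8 on magnesium before the chiral acid is added, and erosion of ee by re-ionisation of the product at C2. The fallback sets out from 3 and 6 and uses the established thermal annulation (PhB(OH)2 1.1 equiv, catalytic propionic acid, toluene, reflux with water removal). This first gives the 2-phenyl-4-styryl-4H-1,3,2-benzodioxaborin F1, which on continued heating loses phenylboronic acid and ring-closes to the racemic chromene F2. Preparative chiral-phase supercritical fluid chromatography of F2 then delivers the (R)-enantiomer, and the fallback comes back to the route at 9.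

2) Step 6, the ring contraction on a chromene without a 4-alkoxy group. The risks are simple 3,4-dimethoxy addition, migration of ring B instead of ring A, acid-induced ionisation at C2, and ligand exchange of the λ3-iodane with the aryl iodide. The fallback sets out from 9 and moves the rearrangement to the ketone oxidation level, where it is documented for flavanones with retention at C2. Mukaiyama hydration (Co(acac)2 cat., PhSiH3, O2, i-PrOH) puts the hydroxyl on the benzylic C4 and gives the flavan-4-ol F3 as a mixture of C4 epimers. Dess–Martin oxidation gives the (R)-flavanone F4. PhI(OAc)2, H2SO4 and HC(OMe)3 then effect the known flavanone ring contraction to the trans methyl ester F5. DIBAL-H reduces the ester and cleaves the pivalate, and the fallback comes back to the route at 12.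

3) Step 9, the final Heck coupling on a substrate with a free phenol, an ester and an electron-rich aryl iodide. The risks are acrolein polymerisation and slow oxidative addition. The fallback sets out from 14: Suzuki–Miyaura vinylation (potassium vinyltrifluoroborate, PdCl2(dppf), Et3N, n-PrOH, 80 °C) gives the 5-vinyl compound F6. Cross-metathesis of F6 with crotonaldehyde (second-generation Hoveyda–Grubbs catalyst, CH2Cl2, 40 °C) gives the E enal, and the fallback comes back to the route at 15.

**Further compounds**
F1 | step 5 | 4-[(E)-2-(6-iodo-8-methoxy-2-phenyl-4H-1,3,2-benzodioxaborin-4-yl)ethenyl]-2-methoxyphenyl 2,2-dimethylpropanoate (racemic) | COc1cc(I)cc2C(/C=C/c3ccc(OC(=O)C(C)(C)C)c(OC)c3)OB(c3ccccc3)Oc12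
F2 | step 5 | racemic 4-(6-iodo-8-methoxy-2H-chromen-2-yl)-2-methoxyphenyl 2,2-dimethylpropanoate | COc1cc(I)cc2C=CC(Oc12)c3ccc(OC(=O)C(C)(C)C)c(OC)c3
F3 | step 6 | 4-[(2R)-4-hydroxy-6-iodo-8-methoxy-3,4-dihydro-2H-chromen-2-yl]-2-methoxyphenyl 2,2-dimethylpropanoate (C4 epimers) | COc1cc(I)cc2C(O)C[C@@H](Oc12)c3ccc(OC(=O)C(C)(C)C)c(OC)c3
F4 | step 6 | 4-[(2R)-6-iodo-8-methoxy-4-oxo-3,4-dihydro-2H-chromen-2-yl]-2-methoxyphenyl 2,2-dimethylpropanoate | COc1cc(I)cc2C(=O)C[C@@H](Oc12)c3ccc(OC(=O)C(C)(C)C)c(OC)c3
F5 | step 6 | methyl (2R,3R)-5-iodo-7-methoxy-2-[3-methoxy-4-(2,2-dimethylpropanoyloxy)phenyl]-2,3-dihydro-1-benzofuran-3-carboxylate | COc1cc([C@@H]2Oc3c(OC)cc(I)cc3[C@H]2C(=O)OC)ccc1OC(=O)C(C)(C)C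
F6 | step 9 | [(2R,3S)-5-ethenyl-2-(4-hydroxy-3-methoxyphenyl)-7-methoxy-2,3-dihydro-1-benzofuran-3-yl]methyl 3-methylbutanoate | COc1cc([C@@H]2Oc3c(OC)cc(C=C)cc3[C@H]2COC(=O)CC(C)C)ccc1O
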